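**Assumptions (one line each):** (i) An anti-Prelog (R)-selective NADPH-dependent ketoreductase (KRED) from a commercial panel accepts the bulky dihydrochalcone and gives ≥98% ee. (ii) Numbered compounds are substrates, intermediates, and building-block reagents that donate carbon to the product. Catalysts and simple reagents appear only in the conditions.

## Retrosynthetic overview
- Kazinol B is a (2S)-flavan: a 7-hydroxychroman-2-yl group on a benzene ring carrying a prenyl group, a free phenol, and a 2,2-dimethylchromene.
- The chroman ring is closed last, by a Mitsunobu etherification with inversion, from an (R)-1,3-diarylpropan-1-ol. A ketoreductase (oxidoreductase class) makes that alcohol from the dihydrochalcone, and this is the only stereocenter.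
- The dihydrochalcone comes from a Claisen–Schmidt aldol of an aryl methyl ketone with a protected 2,4-dihydroxybenzaldehyde, followed by Cu–H 1,4-reduction.
- The benzene ring is built first: allyl Claisen, then allyl→prenyl cross-metathesis, then the pyran ring by propargyl Claisen/6π-electrocyclization.
- Both remaining phenols carry MOM groups, removed in the last step.

## Route

**Step 1**
Reactants: 1 (3',4'-dihydroxyacetophenone); 2 (4-methoxybenzyl chloride)
Product: 3 (1-[3-hydroxy-4-(4-methoxybenzyloxy)phenyl]ethanone)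
Conditions: 2, NaHCO3, NaI (cat.), DMF, 50 °C
Reagents that add atoms: 4-methoxybenzyl chloride, COc1ccc(CCl)cc1
Why: The 4-OH is para to the acetyl group and much more acidic than the 3-OH, so mild-base Williamson etherification alkylates only O-4 and blocks it.

**Step 2**
Reactants: 3; 4 (allyl bromide)
Product: 5 (1-[3-allyloxy-4-(4-methoxybenzyloxy)phenyl]ethanone)
Conditions: 4, K2CO3, acetone, reflux
Reagents that add atoms: allyl bromide, C=CCBr
Why: Williamson O-allylation of the only free phenol prepares the Claisen substrate.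

**Step 3**
Reactants: 5
Product: 6 (1-[2-allyl-3-hydroxy-4-(4-methoxybenzyloxy)phenyl]ethanone)
Conditions: PhNEt2, 190 °C, sealed tube, 6 h
Reagents that add atoms: none
Why: Aromatic Claisen [3,3]-rearrangement; the other ortho position (C-4) is blocked, so the allyl group goes to C-2, between the acetyl and the oxygen, and rearomatization leaves the free 3-OH.

**Step 4**
Reactants: 6; 7 (chloromethyl methyl ether, MOMCl)
Product: 8 (1-[2-allyl-3-(methoxymethoxy)-4-(4-methoxybenzyloxy)phenyl]ethanone)
Conditions: 7, i-Pr2NEt, CH2Cl2, 0 °C → rt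
Reagents that add atoms: MOMCl, COCCl
Why: MOM ether formation protects the hindered phenol, using a small electrophile, and the MOM group survives later base, heat, metathesis, and reduction.

**Step 5**
Reactants: 8
Product: 9 (1-[2-allyl-4-hydroxy-3-(methoxymethoxy)phenyl]ethanone)
Conditions: DDQ, CH2Cl2/H2O (18:1), 0 °C → rt, 1 h
Reagents that add atoms: none
Why: DDQ cleaves the PMB ether by oxidation of the anisyl ring, which leaves the MOM acetal and the allyl group intact and frees O-4 for pyran formation.

**Step 6**
Reactants: 9; 10 (2-methylbut-2-ene)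
Product: 11 (1-[4-hydroxy-3-(methoxymethoxy)-2-(3-methylbut-2-enyl)phenyl]ethanone)
Conditions: 10 (20 equiv), Hoveyda–Grubbs II (5 mol%), CH2Cl2, 40 °C, sealed tube, 16 h
Reagents that add atoms: 2-methylbut-2-ene, CC=C(C)C
Why: Olefin cross-metathesis exchanges the terminal CH2= of the allyl group for Me2C= (propene is expelled), converting allyl to prenyl.

**Step 7**
Reactants: 11; 12 (3-chloro-3-methylbut-1-yne)
Product: 13 (1-[3-(methoxymethoxy)-4-(2-methylbut-3-yn-2-yloxy)-2-(3-methylbut-2-enyl)phenyl]ethanone)
Conditions: 12 (3 equiv), K2CO3, KI, CuI (cat.), DMF, 50 °C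
Reagents that add atoms: 3-chloro-3-methylbut-1-yne, C#CC(C)(C)Cl
Why: Cu-assisted O-alkylation of the phenoxide with the tertiary propargylic chloride gives the 1,1-dimethylpropargyl aryl ether.

**Step 8**
Reactants: 13
Product: 14 (1-[8-(methoxymethoxy)-2,2-dimethyl-7-(3-methylbut-2-enyl)-2H-chromen-6-yl]ethanone)
Conditions: PhNEt2, 200 °C, sealed tube, 4 h
Reagents that add atoms: none
Why: Propargyl Claisen rearrangement to an allenyl dienone, then 1,5-H shift and 6π-oxa-electrocyclization, forms the 2,2-dimethyl-2H-chromene at the only free ortho position.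

**Step 9**
Reactants: 15 (2,4-dihydroxybenzaldehyde); 7 (MOMCl)
Product: 16 (2-hydroxy-4-(methoxymethoxy)benzaldehyde)
Conditions: 7, i-Pr2NEt, CH2Cl2, 0 °C
Reagents that add atoms: MOMCl, COCCl
Why: The 2-OH is hydrogen-bonded to the aldehyde and is less reactive, so MOM etherification occurs only at the more acidic 4-OH and leaves the 2-OH free for the later Mitsunobu ring closure.

**Step 10**
Reactants: 14; 16
Product: 17 ((E)-3-[2-hydroxy-4-(methoxymethoxy)phenyl]-1-[8-(methoxymethoxy)-2,2-dimethyl-7-(3-methylbut-2-enyl)-2H-chromen-6-yl]prop-2-en-1-one)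
Conditions: KOH (5 equiv), EtOH/H2O (9:1), 25 → 50 °C, 24 h; quench with sat. NH4Cl to pH ~6
Reagents that add atoms: none
Why: Claisen–Schmidt aldol condensation; the ketone enolate adds to the aldehyde and dehydration gives the conjugated E-enone. The MOM acetals, chromene, and prenyl group are base-stable.

**Step 11**
Reactants: 17
Product: 18 (dihydrochalcone: 3-[2-hydroxy-4-(methoxymethoxy)phenyl]-1-[8-(methoxymethoxy)-2,2-dimethyl-7-(3-methylbut-2-enyl)-2H-chromen-6-yl]propan-1-one)
Conditions: [(Ph3P)CuH]6 (0.4 equiv), toluene, 0 °C, 2 h; then aq. NH4Cl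
Reagents that add atoms: none
Why: Stryker-type Cu–H conjugate reduction reduces only the enone C=C and leaves the prenyl and chromene olefins and the ketone untouched; no stereocenter is formed.

**Step 12**
Reactants: 18
Product: 19 ((R)-3-[2-hydroxy-4-(methoxymethoxy)phenyl]-1-[8-(methoxymethoxy)-2,2-dimethyl-7-(3-methylbut-2-enyl)-2H-chromen-6-yl]propan-1-ol)
Conditions: anti-Prelog (R)-selective KRED (Lactobacillus-type ADH), NADP+ (1 mol%), GDH, D-glucose (2 equiv), KPi buffer pH 7.0 with DMSO (20% v/v), 30 °C, 48 h
Reagents that add atoms: none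
Why: The ketoreductase transfers hydride from NADPH to one enantiotopic face of the ketone in its chiral active site, so this asymmetric biocatalytic reduction sets the sole stereocenter as (R); glucose/GDH recycles the cofactor.

**Step 13**
Reactants: 19
Product: 20 ((2S)-7-(methoxymethoxy)-2-[8-(methoxymethoxy)-2,2-dimethyl-7-(3-methylbut-2-enyl)-2H-chromen-6-yl]chroman)
Conditions: PPh3 (1.5 equiv), DIAD (1.5 equiv), THF (0.02 M), 0 °C → rt, 3 h
Reagents that add atoms: none
Why: Intramolecular Mitsunobu etherification of the phenol onto the activated benzylic alcohol is an SN2 six-membered ring closure with inversion, so (R)-alcohol becomes (S)-chroman; high dilution and low temperature suppress ionization and elimination.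

**Step 14**
Reactants: 20
Product: 21 (Kazinol B)
Conditions: ZnBr2 (4 equiv), n-PrSH (8 equiv), CH2Cl2, 0 °C, 20 min
Reagents that add atoms: none
Why: The Lewis acid/thiol system cleaves both aryl MOM acetals under near-neutral conditions at 0 °C, leaving the chroman stereocenter, chromene, and prenyl group intact.

## Compound list
1 | 3',4'-dihydroxyacetophenone | CC(=O)c1ccc(O)c(O)c1 | starting material
2 | 4-methoxybenzyl chloride | COc1ccc(CCl)cc1 | starting material
3 | 1-[3-hydroxy-4-(4-methoxybenzyloxy)phenyl]ethanone | CC(=O)c1ccc(OCc2ccc(OC)cc2)c(O)c1 | intermediate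
4 | allyl bromide | C=CCBr | starting material
5 | 1-[3-allyloxy-4-(4-methoxybenzyloxy)phenyl]ethanone | CC(=O)c1ccc(OCc2ccc(OC)cc2)c(OCC=C)c1 | intermediate
6 | 1-[2-allyl-3-hydroxy-4-(4-methoxybenzyloxy)phenyl]ethanone | CC(=O)c1ccc(OCc2ccc(OC)cc2)c(O)c1CC=C | intermediate
7 | chloromethyl methyl ether (MOMCl) | COCCl | starting material
8 | 1-[2-allyl-3-(methoxymethoxy)-4-(4-methoxybenzyloxy)phenyl]ethanone | CC(=O)c1ccc(OCc2ccc(OC)cc2)c(OCOC)c1CC=C | intermediate
9 | 1-[2-allyl-4-hydroxy-3-(methoxymethoxy)phenyl]ethanone | CC(=O)c1ccc(O)c(OCOC)c1CC=C | intermediate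
10 | 2-methylbut-2-ene | CC=C(C)C | starting material
11 | 1-[4-hydroxy-3-(methoxymethoxy)-2-(3-methylbut-2-enyl)phenyl]ethanone | CC(=O)c1ccc(O)c(OCOC)c1CC=C(C)C | intermediate
12 | 3-chloro-3-methylbut-1-yne | C#CC(C)(C)Cl | starting material
13 | 1-[3-(methoxymethoxy)-4-(2-methylbut-3-yn-2-yloxy)-2-(3-methylbut-2-enyl)phenyl]ethanone | CC(=O)c1ccc(OC(C)(C)C#C)c(OCOC)c1CC=C(C)C | intermediate
14 | 1-[8-(methoxymethoxy)-2,2-dimethyl-7-(3-methylbut-2-enyl)-2H-chromen-6-yl]ethanone | CC(=O)c1cc2C=CC(C)(C)Oc2c(OCOC)c1CC=C(C)C | intermediate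
15 | 2,4-dihydroxybenzaldehyde | O=Cc1ccc(O)cc1O | starting material
16 | 2-hydroxy-4-(methoxymethoxy)benzaldehyde | O=Cc1ccc(OCOC)cc1O | intermediate
17 | (E)-chalcone from 14 and 16 | O=C(/C=C/c1ccc(OCOC)cc1O)c1cc2C=CC(C)(C)Oc2c(OCOC)c1CC=C(C)C | intermediate
18 | dihydrochalcone (3-aryl-1-aryl-propan-1-one) | O=C(CCc1ccc(OCOC)cc1O)c1cc2C=CC(C)(C)Oc2c(OCOC)c1CC=C(C)C | intermediate
19 | (R)-1,3-diarylpropan-1-ol | O[C@H](CCc1ccc(OCOC)cc1O)c1cc2C=CC(C)(C)Oc2c(OCOC)c1CC=C(C)C | intermediate
20 | (2S)-bis-MOM flavan | CC(C)=CCc1c([C@@H]2CCc3ccc(OCOC)cc3O2)cc2c(c1OCOC)OC(C)(C)C=C2 | intermediate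
21 | Kazinol B | CC(C)=CCc1c([C@@H]2CCc3ccc(O)cc3O2)cc2c(c1O)OC(C)(C)C=C2 | target

## Totals
- Total steps: 14.
- Longest linear sequence: 13 steps (1 → 3 → 5 → 6 → 8 → 9 → 11 → 13 → 14 → 17 → 18 → 19 → 20 → 21). Step 9, the preparation of 16, runs in parallel.

## Three steps most likely to fail
1. **Step 12 (KRED reduction of the hindered, lipophilic, ortho-substituted diaryl ketone).** The enzyme may show low activity or ee. Fallback: replace it with Ru-catalyzed asymmetric transfer hydrogenation of 18 using (R,R)-TsDPEN-Ru(p-cymene) and HCO2H/Et3N to give the (R)-alcohol, or resolve the racemic alcohol (from NaBH4 reduction of 18) by lipase-catalyzed acylation.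
2. **Step 13 (Mitsunobu closure).** The para-alkoxy benzylic centre can ionize, causing partial racemization or elimination to the styrene. Fallback: use the 2-iodo analogue of aldehyde 16 throughout and the (S)-alcohol from a Prelog-type KRED, then close the ring by Cu-catalyzed intramolecular O-arylation (for example CuI/Me4-phenanthroline, Cs2CO3), which keeps the C–O bond and retains configuration.
3. **Step 6 (allyl→prenyl cross-metathesis).** Trisubstituted-olefin cross-metathesis on a hindered arene can stall or isomerize the allyl group. Fallback: ozonolysis of 9 to the arylacetaldehyde, then Wittig olefination with Ph3P=CMe2 (from i-PrPPh3I and KOt-Bu) to give 11.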